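Ring C is disconnected at the aryl ether bond O1–C8a. O1 links the only stereocentre, C2, to ring A carbon C8a, so arylating the oxygen of a ready-made (S)-carbinol never touches the C2–O bond. The configuration set by an asymmetric aldol reaction is therefore carried into the flavanone. In one operation, palladium-catalysed intramolecular etherification forms O1–C8a and closes ring C as a 4-methylidene flavan. The precursor is an (S)-homoallylic alcohol: the carbinol carbon bears the 2,4,5-trimethoxyphenyl group (latent quinone ring B), and the 1,1-disubstituted alkene (masked C4 ketone) carries the ring A aryl group with bromine at C8a and O5 as a MOM ether.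

Key step: step 11

Remarks on the chemistry:
- Bromine placement: ring bromination of the finished acetophenone at the carbon meta to both methoxy groups would have to compete with bromination of the acetyl group. Bromine is therefore installed first, at the one sterically free C–H of 2,6-dimethoxytoluene.
- O5 protection: O5 is carried as a MOM ether, not a methyl ether. No boron or aluminium halide then meets the flavanone, whose C2–O1 bond is a benzylic ether of a very electron-rich ring until ring B is oxidised.
- Assumption: the catalyst enantiomer in step 7 is the one that gives the (S)-aldol; the mirror-image catalyst is used if the first run shows the opposite sense.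

Step 1
Reactants: 1 2,6-dimethoxytoluene
Product: 3 5-bromo-1,3-dimethoxy-2-methylbenzene, via the pinacol arylboronate 2 (not isolated)
Conditions: [Ir(OMe)(cod)]2 (1.5 mol %), dtbpy (3 mol %), B2pin2, THF, 80 °C; evaporate; CuBr2 (3 equiv), MeOH/H2O 1:1, 80 °C
Reagents that add atoms: copper dibromide, [Cu+2].[Br-].[Br-]; bis(pinacolato)diboron, CC1(C)OB(OC1(C)C)B1OC(C)(C)C(C)(C)O1 (its boron is carried only in 2)
Why: Iridium-catalysed C–H borylation is sterically governed and should pick the only ring C–H without an ortho substituent (para to the methyl group, meta to both methoxy groups), and copper-mediated bromodeboronation then puts bromine on that same carbon.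

Step 2
Reactants: 3 5-bromo-1,3-dimethoxy-2-methylbenzene
Product: 5 6-bromo-2,4-dimethoxy-3-methylbenzaldehyde, via the iminium chloride 4 (not isolated)
Conditions: POCl3, DMF, 0 to 90 °C; then H2O, 0 °C to rt
Reagents that add atoms: N,N-dimethylformamide, CN(C)C=O; water, O
Why: Vilsmeier–Haack formylation should attack one of the two equivalent ring carbons that lie ortho to one methoxy group and para to the other, the only activated sites left.

Step 3
Reactants: 5 6-bromo-2,4-dimethoxy-3-methylbenzaldehyde
Product: 6 1-bromo-3,5-dimethoxy-2,4-dimethylbenzene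
Conditions: Et3SiH (3 equiv), CF3CO2H, CH2Cl2, 0 °C to rt
Reagents that add atoms: none
Why: Ionic hydrogenation reduces the electron-rich aryl aldehyde through its benzylic cation to the methyl group and leaves the aryl bromide alone, which catalytic hydrogenolysis would endanger.

Step 4
Reactants: 6 1-bromo-3,5-dimethoxy-2,4-dimethylbenzene; 7 acetyl chloride
Product: 9 1-(2-bromo-6-hydroxy-4-methoxy-3,5-dimethylphenyl)ethan-1-one, via the dimethoxy ketone 8 (not isolated)
Conditions: AlCl3 (3 equiv), CH2Cl2, 0 °C to rt; then ice-cold 1 M HCl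
Reagents that add atoms: none
Why: Friedel–Crafts acylation can only occur at the single free ring carbon, which is ortho and para to the two methoxy groups, and the excess AlCl3 then cleaves the methyl ether chelated to the new carbonyl group (chelation-controlled demethylation), which frees the future O5 for a protecting group removable without Lewis acid.

Step 5
Reactants: 9 1-(2-bromo-6-hydroxy-4-methoxy-3,5-dimethylphenyl)ethan-1-one
Product: 10 1-[2-bromo-4-methoxy-6-(methoxymethoxy)-3,5-dimethylphenyl]ethan-1-one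
Conditions: MOMCl, i-Pr2NEt, CH2Cl2, 0 to 40 °C
Reagents that add atoms: chloromethyl methyl ether, COCCl
Why: O-Alkylation of the phenol (Williamson type) gives an acetal that is inert to strong base, fluoride, titanium methylidene and palladium chemistry and is later removed by mild protic acid.

Step 6
Reactants: 10 1-[2-bromo-4-methoxy-6-(methoxymethoxy)-3,5-dimethylphenyl]ethan-1-one
Product: 12 {1-[2-bromo-4-methoxy-6-(methoxymethoxy)-3,5-dimethylphenyl]ethenyl}oxy(trimethyl)silane, via the lithium enolate 11 (not isolated)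
Conditions: LiN(SiMe3)2, THF, −78 °C; then Me3SiCl, −78 to 0 °C; non-aqueous work-up
Reagents that add atoms: chlorotrimethylsilane, C[Si](C)(C)Cl
Why: Deprotonation of the methyl ketone (the ring carries no hydrogen and the acetyl methyl is the only acidic site) followed by O-silylation gives the enol silane needed for a Mukaiyama aldol reaction.

Step 7
Reactants: 12 {1-[2-bromo-4-methoxy-6-(methoxymethoxy)-3,5-dimethylphenyl]ethenyl}oxy(trimethyl)silane; 13 2,4,5-trimethoxybenzaldehyde
Product: 15 (3S)-1-[2-bromo-4-methoxy-6-(methoxymethoxy)-3,5-dimethylphenyl]-3-hydroxy-3-(2,4,5-trimethoxyphenyl)propan-1-one, via the trichlorosilyl ether 14 (not isolated)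
Conditions: SiCl4 (1.5 equiv), chiral pentane-1,5-diyl-linked bis(N,N'-dimethyl-1,1'-binaphthyl-2,2'-diamine) bisphosphoramide (5 mol %), i-Pr2NEt (10 mol %), CH2Cl2, −78 °C; then sat. aq. NaHCO3
Reagents that add atoms: silicon tetrachloride, Cl[Si](Cl)(Cl)Cl (its silicon is carried only in 14)
Why: Mukaiyama aldol reaction under Lewis-base activation of SiCl4, in which the chiral bisphosphoramide-bound trichlorosilyl cation binds the aldehyde and screens one face, so that the enol silane (its twisted aryl group makes it behave like a bulky alkyl methyl ketone enolate) should add to the Si face and set C2 as S, the sense to be secured by Mosher ester analysis of 15 on the first run.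

Step 8
Reactants: 15 (3S)-1-[2-bromo-4-methoxy-6-(methoxymethoxy)-3,5-dimethylphenyl]-3-hydroxy-3-(2,4,5-trimethoxyphenyl)propan-1-one
Product: 16 (3S)-1-[2-bromo-4-methoxy-6-(methoxymethoxy)-3,5-dimethylphenyl]-3-[(tert-butyldimethylsilyl)oxy]-3-(2,4,5-trimethoxyphenyl)propan-1-one
Conditions: TBSCl, imidazole, DMF, rt
Reagents that add atoms: tert-butyldimethylsilyl chloride, CC(C)(C)[Si](C)(C)Cl
Why: Standard O-silylation masks the aldol hydroxyl so that the ketone can be methylenated without retro-aldol cleavage or titanium alkoxide formation.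

Step 9
Reactants: 16 (3S)-1-[2-bromo-4-methoxy-6-(methoxymethoxy)-3,5-dimethylphenyl]-3-[(tert-butyldimethylsilyl)oxy]-3-(2,4,5-trimethoxyphenyl)propan-1-one
Product: 17 (1S)-3-[2-bromo-4-methoxy-6-(methoxymethoxy)-3,5-dimethylphenyl]-1-(2,4,5-trimethoxyphenyl)but-3-en-1-yl tert-butyldimethylsilyl ether
Conditions: Cp2TiMe2 (3 equiv), toluene, 70 °C, dark
Reagents that add atoms: dimethyltitanocene, [CH3-].[CH3-].[Ti+4].c1cc[cH-]c1.c1cc[cH-]c1
Why: Petasis methylenation uses a non-basic titanium methylidene that converts hindered, enolisable ketones into 1,1-disubstituted alkenes and avoids the beta-elimination of silanolate that a phosphorus ylide would provoke.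

Step 10
Reactants: 17 (1S)-3-[2-bromo-4-methoxy-6-(methoxymethoxy)-3,5-dimethylphenyl]-1-(2,4,5-trimethoxyphenyl)but-3-en-1-yl tert-butyldimethylsilyl ether
Product: 18 (1S)-3-[2-bromo-4-methoxy-6-(methoxymethoxy)-3,5-dimethylphenyl]-1-(2,4,5-trimethoxyphenyl)but-3-en-1-ol
Conditions: n-Bu4NF, THF, 0 °C to rt
Reagents that add atoms: none
Why: Fluoride-mediated desilylation frees the secondary alcohol, while the aryl bromide, the MOM acetal and the alkene are inert to it.

Step 11
Reactants: 18 (1S)-3-[2-bromo-4-methoxy-6-(methoxymethoxy)-3,5-dimethylphenyl]-1-(2,4,5-trimethoxyphenyl)but-3-en-1-ol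
Product: 19 (2S)-7-methoxy-5-(methoxymethoxy)-6,8-dimethyl-4-methylidene-2-(2,4,5-trimethoxyphenyl)chromane
Conditions: Pd(OAc)2 (5 mol %), 2-(di-tert-butylphosphino)-1,1'-binaphthyl (6 mol %), Cs2CO3 (1.5 equiv), toluene, 80 °C
Reagents that add atoms: none
Why: Zerovalent palladium, formed in the flask from Pd(OAc)2 and the bulky di-tert-butyl(biaryl)phosphine, inserts into the C8a–Br bond, Cs2CO3 converts the bound alcohol into a divalent aryl(alkoxo)palladium chelate with a seven-membered ring, and C–O reductive elimination releases the chromane. The closest known reaction type is the intramolecular Buchwald–Hartwig etherification of aryl bromides with secondary alcohols, which gives 2-substituted chromans. Ring C, six-membered, closes by bond formation between O1 and the ipso carbon C8a of ring A, formally a 6-exo closure onto the arene carbon that is realised as reductive elimination from the palladacycle. No stereocentre is created, and since C2 is not a reaction centre its S configuration from step 7 is kept. The step needs reductive elimination to outrun beta-hydride elimination of the secondary benzylic alkoxide, which the large electron-rich ligand and the two ortho substituents of the aryl group (C8 methyl, C4a alkenyl) favour by crowding the metal. The C4 methylidene group, unlike a ketone, offers no retro-aldol, dehydration or ring-opening path under the carbonate base.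

Step 12
Reactants: 19 (2S)-7-methoxy-5-(methoxymethoxy)-6,8-dimethyl-4-methylidene-2-(2,4,5-trimethoxyphenyl)chromane
Product: 21 (2S)-7-methoxy-5-(methoxymethoxy)-6,8-dimethyl-2-(2,4,5-trimethoxyphenyl)chroman-4-one, via the C4 diol 20 (not isolated)
Conditions: OsO4 (2 mol %), NaIO4 (4 equiv), 2,6-lutidine, 1,4-dioxane/H2O 3:1, rt
Reagents that add atoms: osmium tetroxide, O=[Os](=O)(=O)=O (oxygen carrier, reoxidised by sodium periodate, [Na+].[O-]I(=O)(=O)=O)
Why: Lemieux–Johnson oxidation, in which osmium-catalysed dihydroxylation of the electron-rich 1,1-disubstituted alkene and periodate cleavage of the diol unveil the C4 ketone, with 2,6-lutidine buffering the medium so that the flavanone ring is not opened.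

Step 13
Reactants: 21 (2S)-7-methoxy-5-(methoxymethoxy)-6,8-dimethyl-2-(2,4,5-trimethoxyphenyl)chroman-4-one
Product: 22 (2S)-7-methoxy-2-(4-methoxy-3,6-dioxocyclohexa-1,4-dien-1-yl)-5-(methoxymethoxy)-6,8-dimethylchroman-4-one
Conditions: (NH4)2Ce(NO3)6 (2.5 equiv), MeCN/H2O 2:1, 0 °C
Reagents that add atoms: water, O
Why: Oxidative demethylation with (NH4)2Ce(NO3)6 turns the para-related 2- and 5-methoxy groups of the most electron-rich ring into the 1,4-benzoquinone carbonyls and keeps the 4-methoxy group, while ring A, deactivated by the C4 carbonyl and lacking a para-dioxygen pattern, should stay intact.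

Step 14
Reactants: 22 (2S)-7-methoxy-2-(4-methoxy-3,6-dioxocyclohexa-1,4-dien-1-yl)-5-(methoxymethoxy)-6,8-dimethylchroman-4-one
Product: 23 (2S)-5-hydroxy-7-methoxy-2-(4-methoxy-3,6-dioxocyclohexa-1,4-dien-1-yl)-6,8-dimethylchroman-4-one (CNP0208927.1)
Conditions: CF3CO2H/CH2Cl2 1:9, H2O (2 equiv), 0 °C to rt
Reagents that add atoms: none
Why: Acid-catalysed acetal cleavage of the MOM ether, eased by the peri carbonyl group, frees the hydrogen-bonded 5-OH at a stage where ring B is an electron-poor quinone, so the C2–O1 bond cannot ionise and the stereocentre is safe.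

Compound list
1 | 2,6-dimethoxytoluene | COc1cccc(OC)c1C | starting material
2 | 2-(3,5-dimethoxy-4-methylphenyl)-4,4,5,5-tetramethyl-1,3,2-dioxaborolane | COc1cc(cc(OC)c1C)B1OC(C)(C)C(C)(C)O1 | intermediate (not isolated)
3 | 5-bromo-1,3-dimethoxy-2-methylbenzene | COc1cc(Br)cc(OC)c1C | intermediate
4 | N-[(6-bromo-2,4-dimethoxy-3-methylphenyl)methylidene]-N-methylmethanaminium chloride | C[N+](C)=Cc1c(Br)cc(OC)c(C)c1OC.[Cl-] | intermediate (not isolated)
5 | 6-bromo-2,4-dimethoxy-3-methylbenzaldehyde | O=Cc1c(Br)cc(OC)c(C)c1OC | intermediate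
6 | 1-bromo-3,5-dimethoxy-2,4-dimethylbenzene | Cc1c(Br)cc(OC)c(C)c1OC | intermediate
7 | acetyl chloride | CC(Cl)=O | starting material
8 | 1-(2-bromo-4,6-dimethoxy-3,5-dimethylphenyl)ethan-1-one | CC(=O)c1c(Br)c(C)c(OC)c(C)c1OC | intermediate (not isolated)
9 | 1-(2-bromo-6-hydroxy-4-methoxy-3,5-dimethylphenyl)ethan-1-one | CC(=O)c1c(Br)c(C)c(OC)c(C)c1O | intermediate
10 | 1-[2-bromo-4-methoxy-6-(methoxymethoxy)-3,5-dimethylphenyl]ethan-1-one | CC(=O)c1c(Br)c(C)c(OC)c(C)c1OCOC | intermediate
11 | lithium 1-[2-bromo-4-methoxy-6-(methoxymethoxy)-3,5-dimethylphenyl]ethen-1-olate | [Li+].[O-]C(=C)c1c(Br)c(C)c(OC)c(C)c1OCOC | intermediate (not isolated)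
12 | {1-[2-bromo-4-methoxy-6-(methoxymethoxy)-3,5-dimethylphenyl]ethenyl}oxy(trimethyl)silane | C=C(O[Si](C)(C)C)c1c(Br)c(C)c(OC)c(C)c1OCOC | intermediate
13 | 2,4,5-trimethoxybenzaldehyde | COc1cc(OC)c(C=O)cc1OC | starting material
14 | (3S)-1-[2-bromo-4-methoxy-6-(methoxymethoxy)-3,5-dimethylphenyl]-3-[(trichlorosilyl)oxy]-3-(2,4,5-trimethoxyphenyl)propan-1-one | COc1cc(OC)c([C@@H](O[Si](Cl)(Cl)Cl)CC(=O)c2c(Br)c(C)c(OC)c(C)c2OCOC)cc1OC | intermediate (not isolated)
15 | (3S)-1-[2-bromo-4-methoxy-6-(methoxymethoxy)-3,5-dimethylphenyl]-3-hydroxy-3-(2,4,5-trimethoxyphenyl)propan-1-one | COc1cc(OC)c([C@@H](O)CC(=O)c2c(Br)c(C)c(OC)c(C)c2OCOC)cc1OC | intermediate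
16 | (3S)-1-[2-bromo-4-methoxy-6-(methoxymethoxy)-3,5-dimethylphenyl]-3-[(tert-butyldimethylsilyl)oxy]-3-(2,4,5-trimethoxyphenyl)propan-1-one | COc1cc(OC)c([C@@H](O[Si](C)(C)C(C)(C)C)CC(=O)c2c(Br)c(C)c(OC)c(C)c2OCOC)cc1OC | intermediate
17 | (1S)-3-[2-bromo-4-methoxy-6-(methoxymethoxy)-3,5-dimethylphenyl]-1-(2,4,5-trimethoxyphenyl)but-3-en-1-yl tert-butyldimethylsilyl ether | COc1cc(OC)c([C@@H](O[Si](C)(C)C(C)(C)C)CC(=C)c2c(Br)c(C)c(OC)c(C)c2OCOC)cc1OC | intermediate
18 | (1S)-3-[2-bromo-4-methoxy-6-(methoxymethoxy)-3,5-dimethylphenyl]-1-(2,4,5-trimethoxyphenyl)but-3-en-1-ol | COc1cc(OC)c([C@@H](O)CC(=C)c2c(Br)c(C)c(OC)c(C)c2OCOC)cc1OC | intermediate (key-step precursor)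
19 | (2S)-7-methoxy-5-(methoxymethoxy)-6,8-dimethyl-4-methylidene-2-(2,4,5-trimethoxyphenyl)chromane | COc1cc(OC)c([C@@H]2CC(=C)c3c(OCOC)c(C)c(OC)c(C)c3O2)cc1OC | intermediate (key-step product)
20 | (2S)-4-(hydroxymethyl)-7-methoxy-5-(methoxymethoxy)-6,8-dimethyl-2-(2,4,5-trimethoxyphenyl)chroman-4-ol, both C4 epimers | COc1cc(OC)c([C@@H]2CC(O)(CO)c3c(OCOC)c(C)c(OC)c(C)c3O2)cc1OC | intermediate (not isolated)
21 | (2S)-7-methoxy-5-(methoxymethoxy)-6,8-dimethyl-2-(2,4,5-trimethoxyphenyl)chroman-4-one | COc1cc(OC)c([C@@H]2CC(=O)c3c(OCOC)c(C)c(OC)c(C)c3O2)cc1OC | intermediate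
22 | (2S)-7-methoxy-2-(4-methoxy-3,6-dioxocyclohexa-1,4-dien-1-yl)-5-(methoxymethoxy)-6,8-dimethylchroman-4-one | COC1=CC(=O)C([C@@H]2CC(=O)c3c(OCOC)c(C)c(OC)c(C)c3O2)=CC1=O | intermediate
23 | (2S)-5-hydroxy-7-methoxy-2-(4-methoxy-3,6-dioxocyclohexa-1,4-dien-1-yl)-6,8-dimethylchroman-4-one | COC1=CC(=O)C([C@@H]2CC(=O)c3c(O)c(C)c(OC)c(C)c3O2)=CC1=O | target

Total step count: 14. Longest linear sequence: 14 steps (1 to 23); 7 and 13 are bought.

Steps most likely to fail

1. Step 11. The palladium alkoxide may undergo beta-hydride elimination, which oxidises the carbinol and reduces the C–Br bond, and the hydride so formed may move the exocyclic double bond into ring C. The fallback sets out from 10 and comes back at 21; it creates the stereocentre on a finished ring C by asymmetric conjugate arylation instead.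
 - Hydroxylation of the C–Br bond of 10 (Pd2(dba)3, t-BuXPhos, KOH, 1,4-dioxane/H2O, 100 °C) should give 1-[2-hydroxy-4-methoxy-6-(methoxymethoxy)-3,5-dimethylphenyl]ethan-1-one F1.
 - Condensation with Me2NCH(OMe)2 (toluene, 90 °C) should give the enaminone (E)-3-(dimethylamino)-1-[2-hydroxy-4-methoxy-6-(methoxymethoxy)-3,5-dimethylphenyl]prop-2-en-1-one F2.
 - Cyclisation with loss of dimethylamine (AcOH, toluene, 80 °C) should give 7-methoxy-5-(methoxymethoxy)-6,8-dimethyl-4H-chromen-4-one F3.
 - Enantioselective 1,4-addition of commercial (2,4,5-trimethoxyphenyl)boronic acid (COc1cc(OC)c(B(O)O)cc1OC) under Pd(OCOCF3)2/t-BuPyOx catalysis (NH4PF6, H2O, ClCH2CH2Cl, 60 °C), with the ligand enantiomer that gives 2S, should lead to 21.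

2. Step 7. Facial selectivity may be poor with the twisted, doubly ortho-substituted enol silane, and the Lewis acid may strip the MOM group or dehydrate the very electron-rich aldol. The fallback sets out from 10 and 13 and comes back at 15.
 - Claisen–Schmidt condensation (KOH, EtOH, rt) should give the chalcone (E)-1-[2-bromo-4-methoxy-6-(methoxymethoxy)-3,5-dimethylphenyl]-3-(2,4,5-trimethoxyphenyl)prop-2-en-1-one F4.
 - Asymmetric nucleophilic epoxidation (La(OiPr)3, BINOL, Ph3As=O, t-BuOOH, 4 Å molecular sieves, THF, rt; ligand enantiomer chosen for the 2S,3R oxirane) should give [2-bromo-4-methoxy-6-(methoxymethoxy)-3,5-dimethylphenyl][(2S,3R)-3-(2,4,5-trimethoxyphenyl)oxiran-2-yl]methanone F5.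
 - Regioselective reductive opening of the oxirane C–O bond next to the carbonyl group ((PhSe)2, NaBH4, AcOH, EtOH, 0 °C) should give 15, with the benzylic C–O bond and hence the S configuration untouched.

3. Step 9. Addition of the titanium methylidene to the ketone flanked by bromine and the MOM ether may be too slow, so that thermal loss of silanol or enolisation takes over. The fallback sets out from 16 and comes back at 17; it is a two-stage Peterson olefination.
 - Me3SiCH2Li/CeCl3 (THF, −78 °C) adds to the hindered, enolisable ketone and should give the beta-hydroxysilane (4S)-2-[2-bromo-4-methoxy-6-(methoxymethoxy)-3,5-dimethylphenyl]-4-[(tert-butyldimethylsilyl)oxy]-4-(2,4,5-trimethoxyphenyl)-1-(trimethylsilyl)butan-2-ol F6, as both carbinol epimers.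
 - KH (THF, 0 °C) then triggers syn-elimination of trimethylsilanolate to give 17.

Further compounds
F1 | step 11 | 1-[2-hydroxy-4-methoxy-6-(methoxymethoxy)-3,5-dimethylphenyl]ethan-1-one | CC(=O)c1c(O)c(C)c(OC)c(C)c1OCOC
F2 | step 11 | (E)-3-(dimethylamino)-1-[2-hydroxy-4-methoxy-6-(methoxymethoxy)-3,5-dimethylphenyl]prop-2-en-1-one | CN(C)/C=C/C(=O)c1c(O)c(C)c(OC)c(C)c1OCOC
F3 | step 11 | 7-methoxy-5-(methoxymethoxy)-6,8-dimethyl-4H-chromen-4-one | COCOc1c(C)c(OC)c(C)c2occc(=O)c12
F4 | step 7 | (E)-1-[2-bromo-4-methoxy-6-(methoxymethoxy)-3,5-dimethylphenyl]-3-(2,4,5-trimethoxyphenyl)prop-2-en-1-one | COc1cc(OC)c(/C=C/C(=O)c2c(Br)c(C)c(OC)c(C)c2OCOC)cc1OC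
F5 | step 7 | [2-bromo-4-methoxy-6-(methoxymethoxy)-3,5-dimethylphenyl][(2S,3R)-3-(2,4,5-trimethoxyphenyl)oxiran-2-yl]methanone | COc1cc(OC)c([C@H]2O[C@@H]2C(=O)c2c(Br)c(C)c(OC)c(C)c2OCOC)cc1OC
F6 | step 9 | (4S)-2-[2-bromo-4-methoxy-6-(methoxymethoxy)-3,5-dimethylphenyl]-4-[(tert-butyldimethylsilyl)oxy]-4-(2,4,5-trimethoxyphenyl)-1-(trimethylsilyl)butan-2-ol | COc1cc(OC)c([C@@H](O[Si](C)(C)C(C)(C)C)CC(O)(C[Si](C)(C)C)c2c(Br)c(C)c(OC)c(C)c2OCOC)cc1OC
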